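**Retrosynthetic overview**

1. Numbering follows the phthalide dimers: ring A is the butenolide (C1, O2, C3, C3a, C7a), ring B the cyclohexene (C3a, C4–C7, C7a), ring C the cyclobutane (C6, C7, C3', C8'), and the primed atoms belong to the aryl phthalide. The plan rests on one feature: ring C shares C6–C7 with ring B and its C7–C3' bond is allylic to the tetrasubstituted C3a=C7a alkene of ring A, so it is the 1,3-transposed counterpart of a C3a–C3' bond in a bicyclo[2.2.2]oct-5-en-2-one.
2. Ring A is cut last (O2–C3, silver-catalysed 5-exo-dig lactonisation of a 2-en-4-ynoic acid). The phthalide is cut next (C3'–aryl bond and lactone, from cyclobutanone 17 and an ortho-ester aryl Grignard reagent adding on the convex face).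
3. Ring C and the C7–C3' bond come from a photochemical 1,3-acyl shift of bicyclo[2.2.2]octenone 16, which also moves the alkene to C3a=C7a and leaves the bridgehead alkyne and the ester as a latent ring A.
4. Ketone 16 comes from a dearomatised phenol (o-quinol ester 11; C3', C8', C6, C7, C7a and C3a are the six arene carbons) by Diels–Alder reaction with acrylic acid as ethylene equivalent (C4–C5), decarboxylation, and SmI2 deacyloxylation that sets C8'–H. Absolute configuration enters by separating the C8' epimers of a camphanate.
5. Phenol 9 comes from methyl 3-hydroxy-4-iodobenzoate by Negishi propylation, directed magnesiation/iodination and Sonogashira coupling. Rings form in the order arene → ring B (as the bicyclo[2.2.2]octenone) → ring C → phthalide lactone → ring A.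

Key step: step 10

Remark (assumption on the chemistry): as for other 6-acyloxy-6-alkylcyclohexa-2,4-dienones, the dienophile in step 7 is taken to add on the acyloxy face, so the 4R quinol ester 11 leads to the required series; if the facial preference proved opposite, the 4S epimer that step 6 delivers alongside would be carried through instead.

Abbreviation: (1S)-camphanoyl = (1S,4R)-4,7,7-trimethyl-3-oxo-2-oxabicyclo[2.2.1]heptane-1-carbonyl.

**Route**

Step 1
Reactants: 1 methyl 3-hydroxy-4-iodobenzoate
Product: 2 methyl 4-iodo-3-(methoxymethoxy)benzoate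
Conditions: MOMCl, iPr2NEt, CH2Cl2, 0 °C → rt
Reagents that add atoms: chloromethyl methyl ether, COCCl
Why: O-alkylation of the phenol (Williamson-type acetal formation) gives a MOM ether that masks the phenol during the organometallic steps and later helps to direct the magnesiation.

Step 2
Reactants: 2 methyl 4-iodo-3-(methoxymethoxy)benzoate; 3 propylzinc bromide
Product: 4 methyl 3-(methoxymethoxy)-4-propylbenzoate
Conditions: Pd(dppf)Cl2 (3 mol%), THF, 50 °C
Reagents that add atoms: propylzinc bromide (compound 3), CCC[Zn]Br
Why: Negishi coupling of an aryl iodide with a primary alkylzinc halide; the wide bite angle of dppf favours reductive elimination over β-hydride elimination and the ester is inert to the organozinc.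

Step 3
Reactants: 4 methyl 3-(methoxymethoxy)-4-propylbenzoate
Product: 6 methyl 2-iodo-3-(methoxymethoxy)-4-propylbenzoate, via arylmagnesium chloride 5 (not isolated)
Conditions: TMPMgCl·LiCl, THF, 0 °C; then I2, –20 °C → rt
Reagents that add atoms: iodine, [I][I]
Why: Directed ortho-magnesiation with a hindered magnesium amide should occur at C2, the only position flanked by both the ester and the MOM ether, without attack on the ester; iodinolysis of the aryl–magnesium bond then installs the iodide.

Step 4
Reactants: 6 methyl 2-iodo-3-(methoxymethoxy)-4-propylbenzoate; 7 pent-1-yne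
Product: 8 methyl 3-(methoxymethoxy)-2-(pent-1-yn-1-yl)-4-propylbenzoate
Conditions: Pd(PPh3)2Cl2 (3 mol%), CuI (5 mol%), Et3N, THF, 50 °C, sealed tube
Reagents that add atoms: pent-1-yne (compound 7), CCCC#C
Why: Sonogashira coupling of the aryl iodide; the phenol is kept as its MOM ether so that the ortho-alkynyl phenol cannot cyclise to a benzofuran under the copper/amine conditions.

Step 5
Reactants: 8 methyl 3-(methoxymethoxy)-2-(pent-1-yn-1-yl)-4-propylbenzoate
Product: 9 methyl 3-hydroxy-2-(pent-1-yn-1-yl)-4-propylbenzoate
Conditions: HCl (2 M in MeOH), rt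
Reagents that add atoms: none
Why: Acid-catalysed acetal exchange with methanol removes the MOM group under metal-free, mildly acidic conditions that should leave the ortho-alkynyl phenol and the methyl ester untouched.

Step 6
Reactants: 9 methyl 3-hydroxy-2-(pent-1-yn-1-yl)-4-propylbenzoate; 10 (1S)-camphanic acid
Product: 11 methyl (4R)-4-[(1S)-camphanoyloxy]-3-oxo-2-(pent-1-yn-1-yl)-4-propylcyclohexa-1,5-diene-1-carboxylate
Conditions: Pb(OAc)4 (1.2 equiv) pre-stirred with 10 (8 equiv), CH2Cl2, 0 °C; the two epimers at the new centre separated by chromatography or crystallisation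
Reagents that add atoms: (1S)-camphanic acid (compound 10), OC(=O)[C@@]12CC[C@@](C)(C(=O)O1)C2(C)C
Why: Wessely oxidation in the presence of a carboxylic acid, in which the aryloxy lead carboxylate (tetravalent lead) delivers the acyloxy group to the ortho carbon bearing propyl (the alkynyl-bearing ortho carbon is hindered by the ester); since no dependable enantioselective intermolecular ortho-acyloxylation of a simple phenol is available, the quinol ester is made as the camphanate (a bridgehead acid that resists oxidative decarboxylation), so that the two epimers at the future C8' are diastereomers and the 4R epimer can be separated and assigned by X-ray analysis.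

Step 7
Reactants: 11 the 4R o-quinol camphanate; 12 acrylic acid
Product: 13 (1R,3R,4R,7R)-3-[(1S)-camphanoyloxy]-6-(methoxycarbonyl)-2-oxo-1-(pent-1-yn-1-yl)-3-propylbicyclo[2.2.2]oct-5-ene-7-carboxylic acid (numbering of 16)
Conditions: acrylic acid (10 equiv), BHT (cat.), PhMe, 90 °C
Reagents that add atoms: acrylic acid (compound 12), C=CC(=O)O
Why: Diels–Alder reaction of a cyclohexa-2,4-dienone, in which addition on the acyloxy face sets the bridgeheads C3a and C6 from the C8' centre and the usual ortho/endo orientation places the carboxyl on C4 next to C3a and syn to the alkene; acrylic acid serves as an ethylene equivalent whose carboxyl can be removed without reducing metals, and any regio- or endo/exo isomer at the carboxyl-bearing carbon converges in step 8.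

Step 8
Reactants: 13 the Diels–Alder acid
Product: 15 methyl (1R,3R,4R)-3-[(1S)-camphanoyloxy]-2-oxo-1-(pent-1-yn-1-yl)-3-propylbicyclo[2.2.2]oct-5-ene-6-carboxylate, via Barton ester 14 (not isolated)
Conditions: N-hydroxypyridine-2-thione, DCC, DMAP (cat.), CH2Cl2, 0 °C → rt, dark; then t-BuSH (20 equiv), PhH, hν (tungsten lamp), 15 °C
Reagents that add atoms: none
Why: Barton reductive decarboxylation, in which the thiohydroxamate ester fragments in a radical chain to the secondary C4 radical and this is capped by hydrogen transfer from the thiol, used in large excess so that 1,2-shifts of the neighbouring vinyl or acyl group should not compete; the neutral conditions spare ketone, enoate, alkyne and the acyloxy centre, which a dissolving-metal desulfonylation would endanger.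

Step 9
Reactants: 15 the α-camphanoyloxy ketone
Product: 16 methyl (1R,3R,4R)-2-oxo-1-(pent-1-yn-1-yl)-3-propylbicyclo[2.2.2]oct-5-ene-6-carboxylate (propyl syn to the C4–C5 ethano bridge)
Conditions: SmI2 (2.5 equiv), THF–MeOH, –78 °C; pH 7 phosphate buffer
Reagents that add atoms: none
Why: Reductive cleavage of an α-acyloxy ketone by SmI2 (ketyl formation, loss of camphanoate, second electron transfer) gives the samarium enolate, which methanol should protonate at C8' kinetically from the open face of the C7=C7a bridge so that propyl ends syn to the C4–C5 bridge; the cold neutral work-up guards this centre against epimerisation, and the auxiliary is released.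

Step 10
Reactants: 16 the bicyclo[2.2.2]oct-5-en-2-one
Product: 17 methyl (1R,6S,7R)-8-oxo-3-(pent-1-yn-1-yl)-7-propylbicyclo[4.2.0]oct-2-ene-2-carboxylate (cis ring fusion; propyl on the ring B face)
Conditions: hν (300–320 nm, Pyrex), degassed PhH (0.01 M), rt; stopped at partial conversion, recovered 16 re-irradiated
Reagents that add atoms: none
Why: n→π* excitation of the β,γ-unsaturated ketone is followed by α-cleavage of the C3a–C3' bond to a singlet acyl/allyl radical pair (the allyl part further stabilised by the alkynyl group on C3a) and in-cage recombination at the far allyl terminus C7, which is the photochemical 1,3-acyl shift known for bicyclo[2.2.2]oct-5-en-2-ones going to cis-fused bicyclo[4.2.0]octenones. Ring C closes by this radical-pair recombination, forming C7–C3'; because the acyl carbon stays tied to C6 through C8', it can reach C7 only on the face it left, so the shift is suprafacial and the ring fusion can only be cis. The new centre C7 is therefore set by the existing centre C6, while C6 and C8' are carried over unchanged, which places propyl (syn to the C4–C5 bridge in 16) on the ring B face of the cyclobutane. The step needs the singlet pathway to outrun intersystem crossing to the triplet, which would give the oxa-di-π-methane product, hence direct irradiation without sensitiser (a diene triplet quencher may be added). It also needs the product to survive, since 17 is itself a β,γ-unsaturated cyclobutanone that can shift back or lose CO or a ketene, so light is confined to the long-wavelength edge of the n,π* band of 16 and the run is stopped early with recycling. Cleavage on the C3a side should be preferred over the C8' side because only it gives an allylic radical.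

Step 11
Reactants: 17 the cyclobutanone; 18 methyl 2-iodobenzoate
Product: 21 methyl (1R,6S,7R,8R)-3'-oxo-3-(pent-1-yn-1-yl)-7-propyl-3'H-spiro[bicyclo[4.2.0]oct-2-ene-8,1'-[2]benzofuran]-2-carboxylate, via aryl Grignard reagent 19 (not isolated), via chloromagnesium alkoxide 20 (not isolated)
Conditions: 18, iPrMgCl·LiCl, THF, –40 °C; LaCl3·2LiCl; then 17, –78 → 0 °C; aq. NH4Cl
Reagents that add atoms: methyl 2-iodobenzoate (compound 18), COC(=O)c1ccccc1I
Why: Iodine–magnesium exchange gives the ester-bearing aryl Grignard reagent, whose lanthanum-assisted 1,2-addition to the strained cyclobutanone should outpace enolisation and attack on the enoate ester and should occur on the convex face (anti to ring B and to propyl), setting C3' with its oxygen cis to propyl; the alkoxide then closes the phthalide by 5-exo-trig acyl substitution on the neighbouring aryl ester.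

Step 12
Reactants: 21 the spiro phthalide methyl ester
Product: 23 (1R,6S,7R,8R)-3'-oxo-3-(pent-1-yn-1-yl)-7-propyl-3'H-spiro[bicyclo[4.2.0]oct-2-ene-8,1'-[2]benzofuran]-2-carboxylic acid, via dilithium hydroxy dicarboxylate 22 (not isolated)
Conditions: LiOH, THF–H2O, 40 °C; then 1 M HCl to pH 2
Reagents that add atoms: lithium hydroxide, [Li+].[OH-]
Why: Saponification of the hindered enoate methyl ester; the phthalide, which opens to the hydroxy carboxylate in base, should re-close spontaneously on acidification, and no stereocentre is epimerisable once the cyclobutanone carbonyl is gone.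

Step 13
Reactants: 23 the enyne carboxylic acid
Product: 24 target CNP0248594.2 (Z-butylidene butenolide ring A; 6S,7R,3'R,8'R)
Conditions: AgNO3 (10 mol%), acetone, rt, dark
Reagents that add atoms: none
Why: Silver-catalysed 5-exo-dig lactonisation of a (Z)-2-en-4-ynoic acid, in which anti addition of the carboxylate oxygen and a proton across the silver-activated alkyne closes ring A and gives the Z-butylidene group.

**Compound list**

1 | methyl 3-hydroxy-4-iodobenzoate | COC(=O)c1ccc(I)c(O)c1 | starting material
2 | methyl 4-iodo-3-(methoxymethoxy)benzoate | COCOc1cc(C(=O)OC)ccc1I | intermediate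
3 | propylzinc bromide (0.5 M in THF) | CCC[Zn]Br | starting material
4 | methyl 3-(methoxymethoxy)-4-propylbenzoate | CCCc1ccc(C(=O)OC)cc1OCOC | intermediate
5 | [2-(methoxycarbonyl)-6-(methoxymethoxy)-5-propylphenyl]magnesium chloride (LiCl complex; not isolated) | CCCc1ccc(C(=O)OC)c([Mg]Cl)c1OCOC | intermediate
6 | methyl 2-iodo-3-(methoxymethoxy)-4-propylbenzoate | CCCc1ccc(C(=O)OC)c(I)c1OCOC | intermediate
7 | pent-1-yne | CCCC#C | starting material
8 | methyl 3-(methoxymethoxy)-2-(pent-1-yn-1-yl)-4-propylbenzoate | CCCC#Cc1c(C(=O)OC)ccc(CCC)c1OCOC | intermediate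
9 | methyl 3-hydroxy-2-(pent-1-yn-1-yl)-4-propylbenzoate | CCCC#Cc1c(C(=O)OC)ccc(CCC)c1O | intermediate
10 | (1S)-(–)-camphanic acid, (1S,4R)-4,7,7-trimethyl-3-oxo-2-oxabicyclo[2.2.1]heptane-1-carboxylic acid | OC(=O)[C@@]12CC[C@@](C)(C(=O)O1)C2(C)C | starting material
11 | methyl (4R)-4-[(1S)-camphanoyloxy]-3-oxo-2-(pent-1-yn-1-yl)-4-propylcyclohexa-1,5-diene-1-carboxylate (o-quinol ester; C4 is the future C8') | CCCC#CC1=C(C(=O)OC)C=C[C@@](CCC)(OC(=O)[C@@]23CC[C@@](C)(C(=O)O2)C3(C)C)C1=O | intermediate
12 | acrylic acid | C=CC(=O)O | starting material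
13 | (1R,3R,4R,7R)-3-[(1S)-camphanoyloxy]-6-(methoxycarbonyl)-2-oxo-1-(pent-1-yn-1-yl)-3-propylbicyclo[2.2.2]oct-5-ene-7-carboxylic acid (numbering of 16; acyloxy syn to the ethano bridge, CO2H on skeletal C4 syn to the alkene) | CCCC#C[C@]12[C@H](C(=O)O)C[C@H](C=C1C(=O)OC)[C@@](CCC)(OC(=O)[C@@]34CC[C@@](C)(C(=O)O3)C4(C)C)C2=O | intermediate
14 | 2-thioxopyridin-1(2H)-yl ester of 13 (Barton ester; not isolated) | CCCC#C[C@]12[C@H](C(=O)On3ccccc3=S)C[C@H](C=C1C(=O)OC)[C@@](CCC)(OC(=O)[C@@]45CC[C@@](C)(C(=O)O4)C5(C)C)C2=O | intermediate
15 | methyl (1R,3R,4R)-3-[(1S)-camphanoyloxy]-2-oxo-1-(pent-1-yn-1-yl)-3-propylbicyclo[2.2.2]oct-5-ene-6-carboxylate | CCCC#C[C@]12CC[C@H](C=C1C(=O)OC)[C@@](CCC)(OC(=O)[C@@]34CC[C@@](C)(C(=O)O3)C4(C)C)C2=O | intermediate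
16 | methyl (1R,3R,4R)-2-oxo-1-(pent-1-yn-1-yl)-3-propylbicyclo[2.2.2]oct-5-ene-6-carboxylate (key-step precursor) | CCCC#C[C@]12CC[C@H](C=C1C(=O)OC)[C@@H](CCC)C2=O | intermediate
17 | methyl (1R,6S,7R)-8-oxo-3-(pent-1-yn-1-yl)-7-propylbicyclo[4.2.0]oct-2-ene-2-carboxylate (key-step product) | CCCC#CC1=C(C(=O)OC)[C@@H]2C(=O)[C@H](CCC)[C@@H]2CC1 | intermediate
18 | methyl 2-iodobenzoate | COC(=O)c1ccccc1I | starting material
19 | [2-(methoxycarbonyl)phenyl]magnesium chloride (LiCl complex; not isolated) | COC(=O)c1ccccc1[Mg]Cl | intermediate
20 | chloromagnesium alkoxide of the 1,2-adduct of 19 to 17 (aryl on the convex face; not isolated) | COC(=O)C1=C(C#CCCC)CC[C@H]2[C@@H](CCC)[C@@](c3ccccc3C(=O)OC)(O[Mg]Cl)[C@@H]12 | intermediate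
21 | methyl (1R,6S,7R,8R)-3'-oxo-3-(pent-1-yn-1-yl)-7-propyl-3'H-spiro[bicyclo[4.2.0]oct-2-ene-8,1'-[2]benzofuran]-2-carboxylate | COC(=O)C1=C(C#CCCC)CC[C@H]2[C@@H](CCC)[C@@]3(OC(=O)c4ccccc43)[C@@H]12 | intermediate
22 | dilithium salt of the ring-opened hydroxy dicarboxylic acid from 21 (not isolated) | [Li+].[Li+].[O-]C(=O)C1=C(C#CCCC)CC[C@H]2[C@@H](CCC)[C@@](c3ccccc3C([O-])=O)(O)[C@@H]12 | intermediate
23 | (1R,6S,7R,8R)-3'-oxo-3-(pent-1-yn-1-yl)-7-propyl-3'H-spiro[bicyclo[4.2.0]oct-2-ene-8,1'-[2]benzofuran]-2-carboxylic acid | OC(=O)C1=C(C#CCCC)CC[C@H]2[C@@H](CCC)[C@@]3(OC(=O)c4ccccc43)[C@@H]12 | intermediate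
24 | CNP0248594.2: Z-butylidene butenolide (ring A) fused to cyclohexene ring B, cyclobutane ring C cis-fused at C6–C7, spiro phthalide at C3' with its lactone oxygen cis to propyl and to the ring B carbons (6S,7R,3'R,8'R) | CCC/C=C1\OC(=O)C2=C1CC[C@H]1[C@@H](CCC)[C@@]3(OC(=O)c4ccccc43)[C@@H]21 | target

**Totals**

Total step count: 13. Longest linear sequence: 13 steps (1 → 24).

**Steps most likely to fail, and fallbacks**

Step 10 (key step). The excited ketone may cross into the triplet manifold and rearrange by the oxa-di-π-methane path. The acyl/allyl radical pair may disproportionate through the hydrogen on C8' to a ketene, or the C8' centre may be scrambled by cleavage and re-closure on that side. The cyclobutanone may also be photolysed further (loss of CO or of a ketene). The fallback moves the shift one step earlier, to the fully substituted α-acyloxy ketone, a well-documented substrate class for this photoreaction in which C8' carries no hydrogen. It sets out from 15: irradiation under the conditions of step 10 should give methyl 7-[(1S)-camphanoyloxy]-8-oxo-3-(pent-1-yn-1-yl)-7-propylbicyclo[4.2.0]oct-2-ene-2-carboxylate F1 (propyl on the convex face, acyloxy on the ring B face). SmI2 in THF–MeOH at –78 °C then removes the acyloxy group, and the samarium enolate of the cyclobutanone should be protonated on its convex face. This puts propyl on the ring B face and comes back to the route at 17.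

Step 6. Oxidation may go to the free para position instead of the ortho carbon, acetate may be transferred in place of the hindered camphanate, and the two epimers may resolve poorly on chromatography. The fallback is the classical acetoxylation with separation of enantiomers later. It sets out from 9: Pb(OAc)4 in AcOH at rt should give racemic methyl 4-acetoxy-3-oxo-2-(pent-1-yn-1-yl)-4-propylcyclohexa-1,5-diene-1-carboxylate F2. Diels–Alder reaction with acrylic acid as in step 7 gives the racemic 3-acetoxy analogue of acid 13, F3, and Barton decarboxylation as in step 8 gives racemic methyl 3-acetoxy-2-oxo-1-(pent-1-yn-1-yl)-3-propylbicyclo[2.2.2]oct-5-ene-6-carboxylate F4. The enantiomers of F4 are separated by preparative chromatography on a chiral stationary phase, and SmI2 treatment of the (1R,3R,4R) enantiomer as in step 9 comes back to the route at 16.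

Step 8. The C4 radical may rearrange by 1,2-shift of the adjacent vinyl or acyl group to the stabilised tertiary C3a radical before hydrogen transfer, and thiyl radicals may add to the alkyne. The fallback replaces the radical decarboxylation by a sulfone-based ethylene equivalent that is removed by electron transfer. It sets out from 11: Diels–Alder reaction with phenyl vinyl sulfone (PhMe, 110 °C) should give the 7-(phenylsulfonyl) analogue of 15, F5 (sulfonyl on skeletal C4, syn to the alkene). Na/Hg (6 %) with Na2HPO4 in MeOH–THF at –20 °C then cleaves the carbon–sulfur bond and, as a dissolving-metal reagent, is expected to take out the α-acyloxy group in the same operation, with buffered protonation at C8' from the alkene face. This comes back to the route at 16.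

**Further compounds**

F1 | step 10 | methyl 7-[(1S)-camphanoyloxy]-8-oxo-3-(pent-1-yn-1-yl)-7-propylbicyclo[4.2.0]oct-2-ene-2-carboxylate (cis-fused; propyl on the convex face) | CCCC#CC1=C(C(=O)OC)[C@@H]2C(=O)[C@](CCC)(OC(=O)[C@@]34CC[C@@](C)(C(=O)O3)C4(C)C)[C@@H]2CC1
F2 | step 6 | methyl 4-acetoxy-3-oxo-2-(pent-1-yn-1-yl)-4-propylcyclohexa-1,5-diene-1-carboxylate (racemate; 4R enantiomer drawn) | CCCC#CC1=C(C(=O)OC)C=C[C@@](CCC)(OC(C)=O)C1=O
F3 | step 6 | 3-acetoxy-6-(methoxycarbonyl)-2-oxo-1-(pent-1-yn-1-yl)-3-propylbicyclo[2.2.2]oct-5-ene-7-carboxylic acid (racemate; 1R,3R,4R,7R enantiomer drawn) | CCCC#C[C@]12[C@H](C(=O)O)C[C@H](C=C1C(=O)OC)[C@@](CCC)(OC(C)=O)C2=O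
F4 | step 6 | methyl 3-acetoxy-2-oxo-1-(pent-1-yn-1-yl)-3-propylbicyclo[2.2.2]oct-5-ene-6-carboxylate (racemate, then resolved; 1R,3R,4R enantiomer drawn) | CCCC#C[C@]12CC[C@H](C=C1C(=O)OC)[C@@](CCC)(OC(C)=O)C2=O
F5 | step 8 | methyl 3-[(1S)-camphanoyloxy]-2-oxo-1-(pent-1-yn-1-yl)-7-(phenylsulfonyl)-3-propylbicyclo[2.2.2]oct-5-ene-6-carboxylate (sulfonyl syn to the alkene) | CCCC#C[C@]12[C@H](S(=O)(=O)c3ccccc3)C[C@H](C=C1C(=O)OC)[C@@](CCC)(OC(=O)[C@@]45CC[C@@](C)(C(=O)O4)C5(C)C)C2=O
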